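(All constants were chosen freely, and the outcome is calculated.)

1.73 was the number I carried for birch. It is the wear number W: the over-reaction constant at that temperature, times the run time, times the free share of target, the part not bound as idle adduct.

| setting | maple | oak | birch |
|---|---|---|---|
| substrate | 2.0 × 10⁻⁴ M | 2.0 × 10⁻⁴ M | 2.0 × 10⁻⁴ M |
| coupling partner | 0.240 mM | 0.240 mM | 0.240 mM |
| temperature | 70 °C | 50 °C | 90 °C |
| time | 10 s | 10 s | 10 s |

* the flask that comes out highest in amount of target, in percent of the substrate charged, or "all alike" when all lie within 1.5 percentage points (maple / oak / birch / all alike)
* target at the end, in percent of the substrate charged, maple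
* target at the end, in percent of the substrate charged, oak
* target at the end, in percent of the substrate charged, birch

    substrate + coupling partner → target (k1 = 362 L mol⁻¹ s⁻¹, Ea1 = 47.0 kJ mol⁻¹)
    substrate + 2 coupling partner → side product A (k2 = 1.63 × 10⁶ L² mol⁻² s⁻¹, Ea2 = 14.0 kJ mol⁻¹)
    coupling partner + target ⇌ idle adduct, settled at all times (K3 = 6000 L mol⁻¹, ΔH3 = −20.0 kJ mol⁻¹)
    target → over-reaction product (k4 = 0.0509 s⁻¹, Ea4 = 84.0 kJ mol⁻¹)
    substrate + target → side product B (k5 = 18.2 L mol⁻¹ s⁻¹, Ea5 = 54.0 kJ mol⁻¹)
    (constants at 70 °C)

- percent here means substrate units held: one side product B counts as two
- what is said of target includes idle adduct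
- for a step with 2 of a species take k times the square, and two of it per event
- the constants hold at 70 °C; other temperatures follow from the activation energies and enthalpies

I replaced the falling curve of coupling partner by a flat value c = 0.120 mM, half of the charge, as my guess at its mean. With c flat, substrate decays pseudo-first-order, and target is made and worn as in a simple chain. I then ranked the clocks.

At the top stood the adduct balance, kept at equilibrium by the terms of the problem. It set the free share of target, taken at c. Next came substrate. Its lifetime against both coupling routes was 7.23 s in birch, 14.9 s in maple and 30.3 s in oak.

The wear lifetime of target, the run time over W, was 5.78 s in birch, shorter than that of substrate. In maple W was 0.296, a lifetime of 33.8 s, longer than that of substrate. In oak W was 0.0390, a lifetime of 257 s, again longer. At the foot, in birch, stood the loss of target to side product B, with a lifetime of 96.9 s even at the full substrate charge.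

Reckoned at c, the selectivity, the share of spent substrate going to target, came to 64.9 % in maple, 47.5 % in oak and 77.8 % in birch. The chain then gave me 27.0 % for maple, 13.1 % for oak and 22.8 % for birch. So I chose maple.

The forecast also chose maple, with 24.3 % (23 % to 25.5 %) for maple, 14.5 % (13.7 % to 15.3 %) for oak and 15 % (13.8 % to 16.2 %) for birch. Of birch it wrote: “selectivity is best”. Its birch figure stood below mine.

The flasks gave 25.3 % in maple, 14.8 % in oak and 15.6 % in birch, so maple led, and my birch figure stood 7.2 percentage points too high. With the over-reaction step struck out, birch held 49.8 % of target instead of 15.6 %, the largest single effect. Birch's W times its mean target, read from its values at 5.00 s and 10.0 s as 18.1 %, estimates 31.3 % of over-reaction product, and at the end birch held 36.0 %. In oak, W times a mean target read the same way as 9.05 % estimates 0.353 %, and at the end oak held 0.339 %.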